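A curve that goes flat with substrate still present tempts one to count target made and blame a tired catalyst, so I count what is left.

| setting | winter | noon | flask |
|---|---|---|---|
| substrate | 0.10 M | 0.10 M | 0.10 M |
| reagent | 0.10 M | 0.10 M | 0.100 M |
| free catalyst | 0.17 mM | 0.26 mM | 0.17 mM |
| remark | the very flask that is asked about, followed so far | run made earlier |  |
| time |  |  | 40 min |

- winter (time / min: target / %, substrate / %): 2.50: 63, 39; 6.00: 76, 24; 15.0: 84, 17; 30.0: 85, 16
- noon (time / min: target / %, substrate / %): 2.50: 74, 27; 8.00: 85, 14; 12.0: 84, 11; 20.0: 87, 11

(scatter of a reading: 1.5 percentage points)

* target, in percent of the substrate first charged, at 40 min
* the remedy with the largest gain of target, or "none" below 2 percentage points (red / teal / ochre / green / none)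
* target present, with what was taken out counted in, in percent of the substrate first charged, after red
* target present, with what was taken out counted in, in percent of the substrate first charged, after ochre

- red: at 40 min add reagent, 100% of the amount charged, then wait 40 min
- teal: at 40 min take out 90% of the target then present, then wait 40 min
- ochre: change nothing and wait 40 min more
- green: at 40 min add free catalyst, 50.0% of the amount charged, then wait 40 min

- removed target is counted in
- reactions considered so far: substrate + free catalyst <-> catalyst intermediate A; 2 reagent -> self-condensation product; catalyst intermediate B -> free catalyst + target; reagent + catalyst intermediate A -> catalyst intermediate B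
- additions bring no volume worth counting

The flask asked about is the winter run continued. The listed reactions hold no step that destroys catalyst, and target leaves catalyst intermediate B in one direction, so my working reading is that reagent ended the winter run. Its last two rows, using substrate and the complement of target, put the substrate left at 16.0%.

Reagent goes two ways, and dividing one rate by the other removes time. Let s be the fraction of substrate left, q the reagent charged per substrate, and ρ the ratio defined below. At the stall, s to the power one minus ρ equals one minus q times (one minus ρ). The winter charges give q as one, so I start from a quarter and get 0.253, then 0.254. This ρ is the waste ratio, a selectivity factor: reagent lost to self-condensation per reagent used on substrate, with c(reagent) equal to c(substrate).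

I commit to 84.0% target at 40 min. Target moves from 84% to 85% between 15.0 min and 30.0 min, within the scatter of 1.5 percentage points, so I expect the same after ochre. Green and teal add no reagent, and I expect from them what ochre gives. Red makes q 6.25 on the substrate left, and the right side becomes −3.66. A negative value allows no stall, and the wait is 16.0 times the first winter interval, so I expect target near 100%.

The weak link is that ρ came from the plateau it reproduces. The noon run is a separate test if ρ falls in proportion as catalyst rises. That gives 0.166 and 11.6% substrate left, while the noon rows read the same way give 12.8%.

The forecast gives 84.7% now, red as best, 99.5% after red and 84.8% after ochre, noting that “the last step is irreversible”.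

The flask gives 84.0% at 40 min, 84.0% after ochre and 100% after red. The best remedy is red, with a gain of 16 points, while green gains 0 points and teal 0 points.

    substrate + free catalyst ⇌ catalyst intermediate A (K = 10.0 M⁻¹, k = 380 M⁻¹ s⁻¹)
    2 reagent → self-condensation product (k = 0.0160 M⁻¹ s⁻¹)
    catalyst intermediate B → free catalyst + target (k = 13.0 s⁻¹)
    reagent + catalyst intermediate A → catalyst intermediate B (k = 180 M⁻¹ s⁻¹)

The neighbouring flask holds 0.25 M of substrate with the flask's reagent and catalyst, so q is 0.400 and I keep ρ at 0.254. The right side comes to 0.702, which leaves 62.2% of the substrate and makes 37.8% target. At 40.0 min, the neighbouring flask holds 64.4% substrate, 35.6% target and 0% reagent, with 61.7% of its catalyst standing as catalyst intermediate A.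

The numbers in the tables were computed for an exercise; scatter was added.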